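## Retrosynthetic overview
1. Locants: C1 = CH(OCOAr), C2 = CMe2, C3=C4 (E), C5 (=CH2), C6, C7, C8=C9(Me) (E), C10, C11. Only one ring is made, the eleven-membered carbocycle, and it is closed in the last step at C4–C5.
2. C4–C5: the methyl ketone carbon C5 is used with reversed polarity, as the diazoalkane released from its tosylhydrazone. It is joined on palladium to the alkenyl iodide carbon C4, so two native electrophiles are coupled. The ketone CH3 becomes the exocyclic CH2, and the phenolic acetate falls off in the same flask.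
3. The E-alkenyl iodide comes from a terminal alkyne (hydrostannation, iodolysis). The ester comes from O-acetylvanillic acid.
4. C1–C2: one asymmetric allenylboration of a keto aldehyde with a dimethylallenyl-B(Ipc)2 reagent sets the R carbinol and the quaternary carbon.
5. The keto aldehyde (C5 to C11 plus C1, with the E C8=C9 alkene in place) comes from (E)-geranylacetone by cleaving its isopropylidene end.

Assumption: geranylacetone is bought as (or distilled to) the pure E isomer, O-acetylvanillic acid is bought as such, and the stereocentre in the SMILES is read as R.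

## Route

Step 1
Reactants: 1 (E)-geranylacetone
Product: 3 (4E)-4-methyl-8-oxonon-4-enal, via terminal epoxide 2 (not isolated)
Conditions: mCPBA (1.0 equiv), CH2Cl2, −10 to 0 °C; NaHCO3 wash, crude 2 then H5IO6 (1.2 equiv), THF–H2O, 0 °C to rt
Reagents that add atoms: mCPBA (3-chloroperoxybenzoic acid), O=C(OO)c1cccc(Cl)c1
Why: Prilezhaev epoxidation goes preferentially to the less hindered terminal trisubstituted alkene and periodic acid then hydrolyses the epoxide and cleaves the glycol (Malaprade cleavage) to aldehyde 3 plus acetone, while any epoxide at the inner alkene is cut to small volatile fragments that are lost on purification, and the E alkene of 1 is carried through with no stereocentre at stake.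

Step 2
Reactants: 3 (4E)-4-methyl-8-oxonon-4-enal, 4 3-methylbuta-1,2-diene, 5 (−)-B-chlorodiisopinocampheylborane (from (+)-α-pinene)
Product: 9 (5E,9R)-9-hydroxy-6,10,10-trimethyldodec-5-en-11-yn-2-one, via allenyllithium 6 (not isolated), via allenylborane 7 (not isolated), via borinate 8 (not isolated)
Conditions: 4, n-BuLi, THF, −78 to −20 °C; 5 (1.1 equiv to 3), −78 °C, 1 h; 3, −78 °C, 4 h; then NaOH, H2O2, 0 °C to rt
Reagents that add atoms: 3-methylbuta-1,2-diene, CC(C)=C=C
Why: Brown-type asymmetric allenylboration (carbonyl propargylation), in which allenylborane 7 adds through a closed six-membered SE2' transition state at its dimethyl-bearing gamma carbon, at −78 °C only to the aldehyde and not to the methyl ketone, and the isopinocampheyl groups from (+)-α-pinene steer attack to the Si face in the same sense as the known allyl and prenyl B(Ipc)2 reagents, which sets the R carbinol centre beside the new quaternary carbon.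

Step 3
Reactants: 9 (5E,9R)-9-hydroxy-6,10,10-trimethyldodec-5-en-11-yn-2-one, 10 4-acetoxy-3-methoxybenzoic acid (O-acetylvanillic acid)
Product: 12 (5E,9R)-6,10,10-trimethyl-2-oxododec-5-en-11-yn-9-yl 4-acetoxy-3-methoxybenzoate, via O-acylisourea 11 (not isolated)
Conditions: DCC (1.5 equiv), DMAP (0.3 equiv), CH2Cl2, 0 °C to rt, 24 h
Reagents that add atoms: 4-acetoxy-3-methoxybenzoic acid, CC(=O)Oc1ccc(C(=O)O)cc1OC
Why: Steglich esterification through the O-acylisourea and the acylpyridinium ion acylates the hindered neopentylic alcohol at oxygen, so the C–O bond at the stereocentre is not broken and the R configuration is kept, and the phenol stays masked as an acetate that is shed later without a step of its own.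

Step 4
Reactants: 12 (5E,9R)-6,10,10-trimethyl-2-oxododec-5-en-11-yn-9-yl 4-acetoxy-3-methoxybenzoate
Product: 14 (5E,9R,11E)-12-iodo-6,10,10-trimethyl-2-oxododeca-5,11-dien-9-yl 4-acetoxy-3-methoxybenzoate, via alkenylstannane 13 (not isolated)
Conditions: Bu3SnH (1.3 equiv, slow addition), PdCl2(PPh3)2 (2 mol %), THF, 0 °C to rt; then I2, 0 °C, until the colour persists
Reagents that add atoms: iodine, II
Why: Palladium-catalysed syn hydrostannation places tin on the terminal carbon because the adjacent quaternary carbon blocks the inner position, and iododestannylation goes with retention to give only the E alkenyl iodide, leaving ketone, esters and the trisubstituted alkene alone.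

Step 5
Reactants: 14 (5E,9R,11E)-12-iodo-6,10,10-trimethyl-2-oxododeca-5,11-dien-9-yl 4-acetoxy-3-methoxybenzoate, 15 4-methylbenzenesulfonohydrazide
Product: 19 (1R,3E,8E)-2,2,9-trimethyl-5-methylidenecycloundeca-3,8-dien-1-yl 4-hydroxy-3-methoxybenzoate, via tosylhydrazone 16 (not isolated), via phenol tosylhydrazone 17 (not isolated), via diazoalkane 18 (not isolated)
Conditions: 15 (1.0 equiv), 1,4-dioxane, 60 °C, 2 h; this solution added by syringe pump over 12 h to Pd2(dba)3 (10 mol %), XPhos (40 mol %), LiOtBu (3.3 equiv), 1,4-dioxane, 90 °C, 1 mM final; AcOH quench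
Reagents that add atoms: none
Why: Proposed new method: a macrocyclic version of the palladium-catalysed cross-coupling of N-tosylhydrazones with alkenyl halides (Barluenga coupling, the closest known type, established intermolecularly for dienes and in one pot from the free ketone), in which base releases diazoalkane 18 so that the natively electrophilic carbonyl carbon C5 becomes a carbon nucleophile that attacks the electrophilic alkenylpalladium iodide (divalent palladium) formed by fast oxidative addition of zerovalent palladium at C4, loss of N2 gives a palladium carbene, migratory insertion of the alkenyl group closes the eleven-membered ring with the E geometry kept by the bulky C2 substituent, syn beta-hydride loss from the freely rotating CH3 gives the exocyclic methylene, the excess LiOtBu strips the phenolic acetate, the resulting para-phenoxide shields the hindered benzoate, and the C1 stereocentre is not touched.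

## Compound list
1 | (E)-geranylacetone, (5E)-6,10-dimethylundeca-5,9-dien-2-one | CC(C)=CCC/C(C)=C/CCC(C)=O | starting material
2 | (5E)-8-(3,3-dimethyloxiran-2-yl)-6-methyloct-5-en-2-one (racemic epoxide) | CC1(C)OC1CC/C(C)=C/CCC(C)=O | intermediate
3 | (4E)-4-methyl-8-oxonon-4-enal | O=CCC/C(C)=C/CCC(C)=O | intermediate
4 | 3-methylbuta-1,2-diene | CC(C)=C=C | starting material
5 | (−)-B-chlorodiisopinocampheylborane | C[C@H]1[C@@H](C[C@@H]2C[C@H]1C2(C)C)B(Cl)[C@@H]3C[C@@H]4C[C@H]([C@H]3C)C4(C)C | starting material
6 | 3-methylbuta-1,2-dienyllithium | [Li]C=C=C(C)C | intermediate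
7 | B-(3-methylbuta-1,2-dienyl)diisopinocampheylborane | C[C@H]1[C@@H](C[C@@H]2C[C@H]1C2(C)C)B(C=C=C(C)C)[C@@H]3C[C@@H]4C[C@H]([C@H]3C)C4(C)C | intermediate
8 | diisopinocampheylborinate of 9 | C#CC(C)(C)[C@H](OB([C@@H]1C[C@@H]2C[C@H]([C@H]1C)C2(C)C)[C@@H]3C[C@@H]4C[C@H]([C@H]3C)C4(C)C)CC/C(C)=C/CCC(C)=O | intermediate
9 | (5E,9R)-9-hydroxy-6,10,10-trimethyldodec-5-en-11-yn-2-one | C#CC(C)(C)[C@H](O)CC/C(C)=C/CCC(C)=O | intermediate
10 | 4-acetoxy-3-methoxybenzoic acid | CC(=O)Oc1ccc(C(=O)O)cc1OC | starting material
11 | O-(4-acetoxy-3-methoxybenzoyl)-N,N'-dicyclohexylisourea | CC(=O)Oc1ccc(cc1OC)C(=O)OC(=NC1CCCCC1)NC1CCCCC1 | intermediate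
12 | (5E,9R)-6,10,10-trimethyl-2-oxododec-5-en-11-yn-9-yl 4-acetoxy-3-methoxybenzoate | C#CC(C)(C)[C@H](OC(=O)c1ccc(OC(C)=O)c(OC)c1)CC/C(C)=C/CCC(C)=O | intermediate
13 | (5E,9R,11E)-6,10,10-trimethyl-2-oxo-12-(tributylstannyl)dodeca-5,11-dien-9-yl 4-acetoxy-3-methoxybenzoate | CCCC[Sn](CCCC)(CCCC)/C=C/C(C)(C)[C@H](OC(=O)c1ccc(OC(C)=O)c(OC)c1)CC/C(C)=C/CCC(C)=O | intermediate
14 | (5E,9R,11E)-12-iodo-6,10,10-trimethyl-2-oxododeca-5,11-dien-9-yl 4-acetoxy-3-methoxybenzoate | I/C=C/C(C)(C)[C@H](OC(=O)c1ccc(OC(C)=O)c(OC)c1)CC/C(C)=C/CCC(C)=O | intermediate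
15 | 4-methylbenzenesulfonohydrazide | Cc1ccc(cc1)S(=O)(=O)NN | starting material
16 | N-tosylhydrazone of 14 (C=N geometry not defined) | I/C=C/C(C)(C)[C@H](OC(=O)c1ccc(OC(C)=O)c(OC)c1)CC/C(C)=C/CCC(C)=NNS(=O)(=O)c1ccc(C)cc1 | intermediate
17 | deacetylated N-tosylhydrazone (free phenol, present as its lithium salts) | I/C=C/C(C)(C)[C@H](OC(=O)c1ccc(O)c(OC)c1)CC/C(C)=C/CCC(C)=NNS(=O)(=O)c1ccc(C)cc1 | intermediate
18 | (5E,9R,11E)-2-diazo-12-iodo-6,10,10-trimethyldodeca-5,11-dien-9-yl 4-hydroxy-3-methoxybenzoate | I/C=C/C(C)(C)[C@H](OC(=O)c1ccc(O)c(OC)c1)CC/C(C)=C/CCC(C)=[N+]=[N-] | intermediate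
19 | (1R,3E,8E)-2,2,9-trimethyl-5-methylidenecycloundeca-3,8-dien-1-yl 4-hydroxy-3-methoxybenzoate (CNP0416843.1) | C=C1/C=C/C(C)(C)[C@H](OC(=O)c2ccc(O)c(OC)c2)CC/C(C)=C/CC1 | target

## Count and risks
Total step count: 5. Longest linear sequence: 5 (1 to 19).

**Step 5 is the most at risk.**
- What can go wrong: the substrate can oligomerise, the diazoalkane can collapse to Bamford–Stevens alkenes before palladium captures it, or beta-hydride loss can come from the ring CH2 at C6 and give the endocyclic diene.
- The fallback sets out from 14 and comes back at 19.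
- The ketone of 14 is condensed with 1,2-bis(tert-butyldimethylsilyl)hydrazine (catalytic Sc(OTf)3) to the N-silyl hydrazone F1.
- I2 and 2-tert-butyl-1,1,3,3-tetramethylguanidine (Barton vinyl iodide synthesis) turn it into the bis(alkenyl iodide) F2, whose new terminus is the 2-iodo-1-alkene. The exocyclic methylene is thus fixed before ring closure.
- A one-pot stannylation and Stille ring closure (Stille–Kelly coupling, (Me3Sn)2, Pd(PPh3)4, dioxane, high dilution) joins the two iodide-bearing carbons to give the macrocyclic acetate F3.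
- K2CO3 in MeOH removes the phenolic acetate to give 19.

**Step 2 is second.**
- What can go wrong: the dimethylallenyl B(Ipc)2 reagent extrapolates from the allyl, prenyl and parent allenyl reagents, so the ee or the rate at −78 °C may fall short.
- The fallback sets out from 3 and comes back at 9.
- Aldehyde 3 is coupled with 2-methyl-4-(trimethylsilyl)but-1-en-3-yne by ruthenium-catalysed transfer hydrogenation. Conditions are Ru(O2CCF3)2(CO)(PPh3)2, the BINAP enantiomer matched to the R carbinol, 2-propanol as hydrogen donor, THF, 95 °C. The product is the silyl alkynol F4.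
- K2CO3 in MeOH removes the silyl group to give 9.

**Step 1 is third.**
- What can go wrong: the two trisubstituted alkenes of 1 differ little towards mCPBA, so the yield may be low.
- The fallback sets out from 1 and comes back at 2.
- NBS in THF–water, where the coiled chain exposes only its end, gives the terminal bromohydrin F5.
- K2CO3 in MeOH closes it to epoxide 2, which is cleaved with H5IO6 as in step 1.

## Further compounds
F1 | step 5 | N-(tert-butyldimethylsilyl)hydrazone of 14 | I/C=C/C(C)(C)[C@H](OC(=O)c1ccc(OC(C)=O)c(OC)c1)CC/C(C)=C/CCC(C)=NN[Si](C)(C)C(C)(C)C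
F2 | step 5 | (1E,4R,7E)-1,11-diiodo-3,3,7-trimethyldodeca-1,7,11-trien-4-yl 4-acetoxy-3-methoxybenzoate | I/C=C/C(C)(C)[C@H](OC(=O)c1ccc(OC(C)=O)c(OC)c1)CC/C(C)=C/CCC(I)=C
F3 | step 5 | (1R,3E,8E)-2,2,9-trimethyl-5-methylidenecycloundeca-3,8-dien-1-yl 4-acetoxy-3-methoxybenzoate | C=C1/C=C/C(C)(C)[C@H](OC(=O)c2ccc(OC(C)=O)c(OC)c2)CC/C(C)=C/CC1
F4 | step 2 | (5E,9R)-9-hydroxy-6,10,10-trimethyl-12-(trimethylsilyl)dodec-5-en-11-yn-2-one | C[Si](C)(C)C#CC(C)(C)[C@H](O)CC/C(C)=C/CCC(C)=O
F5 | step 1 | (5E)-9-bromo-10-hydroxy-6,10-dimethylundec-5-en-2-one (racemic) | CC(C)(O)C(Br)CC/C(C)=C/CCC(C)=O
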